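Each product takes up one substrate and one reagent, so c(reagent) minus c(substrate) stays where the charge put it: 600 mM in the alpha run, 600 mM in the beta run and 600 mM in the epsilon run. The meeting started from that constant.

| flask | substrate | reagent | free catalyst | time |
|---|---|---|---|---|
| alpha | 0.600 M | 1.20 M | 0.0480 M |  |
| epsilon | 0.360 M | 0.960 M | 0.0480 M |  |
| beta | 0.600 M | 1.20 M | 0.0240 M |  |
| theta | 0.600 M | 1.20 M | 0.0480 M | 12 h |

- alpha run (time / h: [substrate] / M): 0.18: 0.541; 0.55: 0.446; 1.1: 0.350; 1.7: 0.274; 2.4: 0.227; 3.2: 0.188; 4.1: 0.173
- epsilon run (time / h: [substrate] / M): 0.18: 0.327; 0.55: 0.269; 1.1: 0.214; 1.7: 0.175; 2.4: 0.140; 3.2: 0.122; 4.1: 0.108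
- beta run (time / h: [substrate] / M): 0.18: 0.563; 0.55: 0.489; 1.1: 0.420; 1.7: 0.364; 2.4: 0.325; 3.2: 0.304; 4.1: 0.304

(each reading ± 0.003 M)

- Overall: substrate + reagent -> product, with free catalyst as catalyst.
- Constant volume, constant temperature.
- Bound and free are read together.
- "The second partner" is reagent.
- An order is taken over about fifteen percent of the charge, up and down.

* reaction order in [free catalyst] at the outset, round the charge of the alpha run, defined at two percent of the substrate turned into product
* the epsilon run starts with 0.240 M less of substrate and of reagent than the alpha run, and with no product. Compared where both hold the same amount of substrate, once fifteen percent of what the epsilon run was charged with has turned into product, is the epsilon run faster, slower or alike (within a tenth)?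
* substrate in the theta run at 12 h, as a share of the substrate charged

The minute-taker proposed a clock: the natural logarithm of c(reagent)/c(substrate), counted from its value at the charge (the integrated second-order plot). With the excess constant, its speed is the excess times the apparent second-order constant, so substrate and reagent are divided out.

The minute-taker read the alpha clock at 0.290 h⁻¹ up to 0.55 h. The beta clock ran at 0.195 h⁻¹ over the same stretch, which gave the minute-taker a catalyst order of 0.567.

Late in the alpha run, from 2.4 h to 4.1 h, the clock had slowed to 0.120 h⁻¹. The minute-taker froze that fall as a straight line through the two speeds, each placed at the middle of its stretch. That line reaches zero speed at 5.36 h. At 4.1 h the alpha clock reads 0.804, and the line gives it a speed of 0.0717 h⁻¹.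

On that line the clock comes to rest well before the 12 h asked of the theta run, which has the alpha charge. It rests at 0.849, the stopping clock, the value where a flask's clock comes to rest. Through the constant excess, that leaves 27.2% of the substrate.

The beta run read 0.304 M at 3.2 h and 0.304 M at 4.1 h, a clock of 0.397 at the last reading. With a scatter of 0.003 M on each reading, that pair does not show that the beta clock has stopped.

The forecaster gave an order of 0.6 (from 0.42 to 0.8), called the epsilon run faster, and put the share at 26.5% (from 22.5% to 28.5%). The forecaster held that “this is not equilibrium; the catalyst dies”. The minute-taker's share stood 0.70 percentage points higher, inside that range.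

The simulation gives 26.8% in the theta run at 12 h, an order of 0.53, and the epsilon run faster, at 1.3 times the alpha rate at equal substrate.

    free catalyst + substrate ⇌ catalyst-substrate complex (241.9 M⁻¹ h⁻¹, 1224 h⁻¹)
    catalyst-substrate complex + reagent → product + free catalyst (2182 M⁻¹ h⁻¹)
    2 free catalyst ⇌ resting dimer, settled at all times (1760 M⁻¹)
    free catalyst → spent catalyst (5.472 h⁻¹)

The joining of free catalyst into the resting dimer, the resting state, makes no difference to that share. The stopping clock, 0.849 as reckoned and 0.861 from that share, is larger than the 0.397 read at 4.1 h in the beta run, about twice that reading, and the beta run was charged with 0.0240 M of free catalyst against 0.0480 M in the theta run.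

(The data were generated by integration from invented constants; the scatter is artificial.)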